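If the levelling of the runs below is a balance, two times carry it: the time two ends need to meet and the time after which a link seems to be lost again.

| flask | Z | L | G | remark | time |
|---|---|---|---|---|---|
| Wednesday's | 0.50 M | 0.66 equiv | 10 mM | run made earlier |  |
| Monday's | 0.50 M | 1.5 equiv | 10 mM | run made earlier |  |
| Saturday's | 0.50 M | 0.98 equiv | 20 mM | run made earlier |  |
| flask | 0.50 M | 0.980 equiv | 10.0 mM |  | 4.0 min |

- Wednesday's (time / min: Q / %, Z / %): 0.667: 31.7, 67.7; 1.33: 39.5, 59.5; 2.00: 41.3, 55.2; 2.50: 43.2, 54.5
- Monday's (time / min: Q / %, Z / %): 0.667: 55.2, 42.6; 1.33: 71.6, 26.5; 2.00: 73.9, 23.6; 2.50: 77.9, 18.5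
- Saturday's (time / min: Q / %, Z / %): 0.667: 38.7, 55.2; 1.33: 52.9, 44.1; 2.00: 57.2, 37.2; 2.50: 58.7, 36.7

(standard deviation of a reading: 1 percentage point)

- each monomer carries two end groups and G one, which caps an end: a chain counts once for every two ends that are left, dead ends included; the units are half of the end groups of the two monomers charged
- what has gone from Z into another species counts as reacted, even if it can come back

- average number of monomer units in a chain (unreacted monomers counted as chains of one) at 4.0 min
- part of the Z that has reacted at 4.0 min

Saturday's last reading, counting as L what linking would leave, gives an apparent [Q]/([Z][L]) of 8.14 M⁻¹; its first, by the integrated second-order law with the way back ignored, gives a rate constant k of 0.0333 M⁻¹ s⁻¹. In the flask I let G cap its own charge of Z, which starts Z and L each at 0.490 M, so ends meet in 1.02 min and a link seems to last 4.08 min. Their ratio is the stall number, 3.99. With the way back kept the approach is exponential with time constant 0.990 min, shorter than 4.0 min, so I put the flask on its plateau, where the stall number gives the linked fraction of [Z] as 60.9 %. That makes Q 59.7 % of the Z charged, c 61.7 % and dp 2.52.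

The forecast gives 2.52 and 62 %, saying “So linking is reversible”.

The flask gives 2.68 and 64.0 %.

    L → E (k = 0.00460 s⁻¹)
    Z + G → X (k = 0.400 M⁻¹ s⁻¹)
    Z + L ⇌ Q (K = 49.0 M⁻¹, k = 0.0400 M⁻¹ s⁻¹)

At 4.00 min the flask holds Q at 62.0 %. In a neighbour flask with 2.0 M of Z, the equivalents of L and the time held, the stall number becomes 16.0 and the linked fraction 77.9 %, so I reckon Q at 76.3 %; that flask gives dp 5.40 and Q 80.7 %.

All runs were computed with made-up constants; the scatter is artificial.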